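| flask | substrate | gas phase | catalyst | remark | time |
|---|---|---|---|---|---|
| dusk | 1.5 M | 140 mM (held) | 0.28 mol% | run made earlier |  |
| dawn | 1.5 M | 140 mM (held) | 0.44 mol% | run made earlier |  |
| winter | 2.2 M | 140 mM (held) | 0.2 mol% | run made earlier |  |
| blue | 1.5 M | 140 mM (held) | 0.2 mol% |  | 12 min |
| violet | 1.5 M | 140 mM (held) | 0.2 mol% |  | 40 min |

| run | time / min | substrate / % | product / % |
|---|---|---|---|
| dusk | 1.00 | 99.1 | 3.2 |
| dusk | 2.00 | 94.8 | 6.1 |
| dusk | 3.00 | 91.3 | 8.5 |
| dusk | 5.00 | 83.7 | 16.4 |
| dusk | 8.00 | 72.2 | 27.2 |
| dusk | 15.0 | 50.1 | 47.4 |
| dawn | 1.00 | 95.4 | 2.2 |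
| dawn | 2.00 | 93.6 | 7.3 |
| dawn | 3.00 | 88.8 | 10.0 |
| dawn | 5.00 | 80.5 | 18.6 |
| dawn | 8.00 | 69.1 | 30.0 |
| dawn | 15.0 | 44.4 | 56.9 |
| winter | 3.00 | 92.0 | 7.0 |
| winter | 6.00 | 84.3 | 16.2 |
| winter | 8.00 | 78.0 | 20.7 |
| winter | 12.0 | 67.0 | 32.4 |
| winter | 15.0 | 60.3 | 39.1 |

(each reading ± 1 percentage point)

- which of these there is most of at the end, counted by the substrate in it, blue (substrate / product)
- which of these there is most of at the end, counted by the substrate in it, violet (substrate / product)
- how much there is at the end of the one of these that leads, in percent of the substrate charged: blue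
- how much there is at the end of the one of these that leads, in percent of the substrate charged: violet

- at the start none of the gas phase is in solution
- a reading or a percentage of product counts all its forms, free or not

- I decide to time blue and violet by one rate law and to leave both closed, stirred and under the held gas: t = G(1 − x) − K ln x, where x is the fraction of substrate left at time t. This is the integrated Michaelis–Menten shape, two resistances in series.
- The last readings of dusk and dawn give G = 20.7 min, the gas time, meaning the minutes the charge needs at the ceiling of gas supply. They also give K = 9.47 min, the catalyst time at blue's loading, which scales inversely with loading.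
- Winter took no part in that fit, so it is a check. G grows with the charge and K shrinks with it, which puts its last reading at 15.3 min, and it was taken at 15.0 min.
- At the start of blue G stands above K, so gas crossing is the larger of two resistances that share the control of the rate. The starting rate gives substrate 60.2% at 12 min; putting the mean of that and the start back into K/x gives 63.1%, so substrate leads.
- In violet I go round x = exp(−(t − G(1 − x))/K), which gives 13.0%, 9.79%, 10.5%. Product leads at about 89.5%.
- Don't expect the rate to follow the loading: dawn carries 1.57 times dusk's loading, and its substrate reading at 15.0 min stands at 44.4% against dusk's 50.1%.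
- The forecast says substrate at 65% in blue and product at 95% in violet, expecting “a tail as it runs out”; my violet figure is lower.

The flasks give substrate at 64.3% in blue and product at 88.7% in violet.

    substrate + dissolved gas + catalyst → catalyst + product (k = 260 M⁻² min⁻¹)
    gas phase ⇌ dissolved gas, rate k2*(csat - [dissolved gas]) (kL = 0.550 min⁻¹)
    dissolved gas → decomposed reagent (k = 0.0380 min⁻¹)
    crystals ⇌ product, rate k4*(cs4 - [product]) while solid is left; crystals form when [product] > cs4 (solubility = 0.390 M, k = 11.0 min⁻¹)

- In violet at 40 min, K/x has reached 83.9 min against G of 20.7 min, so the catalyst side has taken over the tail.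
- The main reason violet's product stands at 88.7% and not at blue's 35.7% is the difference in time.
- A neighbour of blue charged with 0.05 mol% of catalyst has K = 37.9 min. The law then gives substrate 80.9% at 12 min, and that neighbour flask holds 83%.

The numbers in the tables are calculated with made-up constants; the scatter is artificial.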